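**Plan**
- Retrosynthesis: the imidazole is opened at N1–C2 and N1–C5 (N1 = ammonia); then the N3–C4 bond and the bond from C4 to C3 of the 6-bromoindole are cut together.
- Enabling feature: imidazole C4 carries both the nucleophilic C3 of the 6-bromoindole ring and N3, and N3 is acylated by C2 (the former indole-3-carbonyl carbon). C4 is therefore an N-acyliminium carbon, and C5 is the masked CHO of glyoxal monoacetal.
- Forward, chain assembly: amide 1, aldehyde 2 and 6-bromoindole 3 are joined in one pot (hemiaminal 4, N-acyliminium ion 5) to the open-chain amido acetal 6; no ring forms here.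
- Forward, ring closure: NH4OAc/AcOH unmasks C5 (aldehyde 7), brings in N1 (aldimine 8) and closes the imidazole, the only ring made on the route, to give 9.
- Stereochemistry: the target has no stereocentre; the single sp3 centre of 6 (future C4) is formed racemic and is flattened on aromatisation.

Key step: step 1

Remark: nortopsentin C has no stereogenic element, so the structure given is one achiral compound and no enantioselective step is needed. The imidazole is drawn as the 1H-4-(bromoindolyl) tautomer.

**Step 1**
Reactants: 1 1H-indole-3-carboxamide; 2 2,2-dimethoxyacetaldehyde; 3 6-bromo-1H-indole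
Product: 6 racemic N-[1-(6-bromo-1H-indol-3-yl)-2,2-dimethoxyethyl]-1H-indole-3-carboxamide, via hemiaminal 4 (not isolated), via N-acyliminium ion 5 (not isolated)
Conditions: 1 (1.2 equiv), 2 (60 wt % aq., 1.0 equiv), Et3N (5 mol %), THF, 50 °C; PhMe azeotrope; then 3 (0.9 equiv), (PhO)2P(O)OH (10 mol %), 4 Å MS, MeCN, 0 °C → rt
Reagents that add atoms: none
Why: Triethylamine-catalysed addition of the amide N–H of 1 to the electron-poor aldehyde 2 gives hemiaminal 4; after water is stripped, diphenyl phosphate ionises 4 to N-acyliminium ion 5, which C3 of 3 attacks, and loss of the C3 proton gives 6, so the N3–C4 bond and the bond from C4 to C3 of the bromoindole are made in one flask. The closest known reaction type is the three-component aza-Friedel–Crafts (Tscherniac–Einhorn-type) amidoalkylation of indoles by an aldehyde and a primary amide or carbamate, which is established for activated aldehydes such as glyoxylates. No ring is closed. The one new stereocentre, the carbon that carries N, the indolyl group and the acetal, is formed without any controlling element as a racemate, which is harmless because it becomes the sp2 carbon C4 of the imidazole. The step needs attack through C3 and not N1 of 3, which the enamine-like reactivity of an N–H indole under acid secures, and it needs mono-addition instead of bis(indolyl)methane formation, which is secured by binding 2 as 4 before 3 is added (1 in slight excess, 3 limiting), by the weak acid buffered by its own anion, and by the two acetal oxygens next to the new carbon, which disfavour loss of the amide to an alkylideneindoleninium ion. The acetal should persist because its ionisation next to the N,O-substituted carbon is inductively slowed and water is removed.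

**Step 2**
Reactants: 6 racemic N-[1-(6-bromo-1H-indol-3-yl)-2,2-dimethoxyethyl]-1H-indole-3-carboxamide
Product: 9 nortopsentin C [4-(6-bromo-1H-indol-3-yl)-2-(1H-indol-3-yl)-1H-imidazole], via amido aldehyde 7 (not isolated), via amido aldimine 8 (not isolated)
Conditions: NH4OAc (20 equiv), AcOH–H2O (20:1), 100 °C
Reagents that add atoms: ammonium acetate, CC(=O)[O-].[NH4+]
Why: Hot acetic acid unmasks the aldehyde (7), ammonia condenses with it to aldimine 8 (in equilibrium with its enamine), whose nitrogen adds to the amide carbonyl in a 5-exo-trig closure, and loss of water aromatises the ring, which is the standard imidazole synthesis from α-acylamino carbonyl compounds and ammonium acetate; the aryl bromide and both N–H indoles should be inert to these metal-free, weakly acidic conditions.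

**Compound list**
1 | 1H-indole-3-carboxamide | NC(=O)c1c[nH]c2ccccc12 | starting material
2 | 2,2-dimethoxyacetaldehyde (glyoxal mono-dimethyl acetal, commercial 60 wt % aqueous solution) | COC(OC)C=O | starting material
3 | 6-bromo-1H-indole | Brc1ccc2cc[nH]c2c1 | starting material
4 | racemic N-(1-hydroxy-2,2-dimethoxyethyl)-1H-indole-3-carboxamide (hemiaminal) | COC(OC)C(O)NC(=O)c1c[nH]c2ccccc12 | intermediate
5 | (2,2-dimethoxyethylidene)(1H-indole-3-carbonyl)iminium (N-acyliminium ion) | COC(OC)C=[NH+]C(=O)c1c[nH]c2ccccc12 | intermediate
6 | racemic N-[1-(6-bromo-1H-indol-3-yl)-2,2-dimethoxyethyl]-1H-indole-3-carboxamide | COC(OC)C(NC(=O)c1c[nH]c2ccccc12)c1c[nH]c2cc(Br)ccc12 | intermediate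
7 | racemic N-[1-(6-bromo-1H-indol-3-yl)-2-oxoethyl]-1H-indole-3-carboxamide (amido aldehyde) | O=CC(NC(=O)c1c[nH]c2ccccc12)c1c[nH]c2cc(Br)ccc12 | intermediate
8 | racemic N-[1-(6-bromo-1H-indol-3-yl)-2-iminoethyl]-1H-indole-3-carboxamide (amido aldimine) | N=CC(NC(=O)c1c[nH]c2ccccc12)c1c[nH]c2cc(Br)ccc12 | intermediate
9 | nortopsentin C, 4-(6-bromo-1H-indol-3-yl)-2-(1H-indol-3-yl)-1H-imidazole (achiral) | Brc1ccc2c(-c3c[nH]c(-c4c[nH]c5ccccc45)n3)c[nH]c2c1 | target

**Totals**
Total step count: 2. Longest linear sequence: 2 (three components converge in step 1).

**Steps most likely to fail**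
The route has only two steps, so both are ranked and no third can be named.

1. Step 1. Over-alkylation is the main risk. Aldehyde released by reversal of hemiaminal formation, or the product after acid-induced loss of its amide, can be captured by a second indole to give a bis(indolyl)methane. Ionisation of the acetal instead of the hemiaminal is a second risk.
   Fallback: it sets out from 1 and 2 and returns to the route at 6, so the aldehyde never meets the indole.
   - 1, 2 and sodium p-toluenesulfinate in aqueous formic acid/MeOH at rt should give the crystalline α-amido sulfone N-[2,2-dimethoxy-1-(4-methylbenzenesulfonyl)ethyl]-1H-indole-3-carboxamide F1, which is washed free of aldehyde.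
   - Anhydrous K2CO3/Na2SO4 in THF should eliminate sulfinate from F1 and give the N-acylimine N-(2,2-dimethoxyethylidene)-1H-indole-3-carboxamide F2, used as a filtered solution.
   - 3 and diphenyl phosphate (5 mol %) are added to F2 at −20 °C; acid-catalysed aza-Friedel–Crafts addition of the indole to the preformed N-acylimine should give 6.

2. Step 2. Nitrogen attack on the weakly electrophilic, vinylogous-urea-type amide carbonyl may be slow. Closure through the amide oxygen (oxazole formation), or acid-induced loss of the amide from the indolylmethyl carbon on long heating, could then take over.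
   Fallback: it sets out from 6 and returns at 9, and places N1 on C2 before the ring is closed.
   - Lawesson's reagent in THF at 50 °C should convert 6 into the thioamide N-[1-(6-bromo-1H-indol-3-yl)-2,2-dimethoxyethyl]-1H-indole-3-carbothioamide F3.
   - Methyl iodide in acetone should S-methylate F3 to the thioimidate methyl N-[1-(6-bromo-1H-indol-3-yl)-2,2-dimethoxyethyl]-1H-indole-3-carbimidothioate F4.
   - Ammonia in methanol should displace the methylthio group of F4 and give the amidine N'-[1-(6-bromo-1H-indol-3-yl)-2,2-dimethoxyethyl]-1H-indole-3-carboximidamide F5.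
   - Aqueous HCl in MeOH at 40 °C should cyclise F5 to 9, the classical closure of N-(2,2-dialkoxyethyl)amidines to 2-substituted imidazoles, in which no oxygen nucleophile can compete.

**Further compounds**
F1 | step 1 | racemic N-[2,2-dimethoxy-1-(4-methylbenzenesulfonyl)ethyl]-1H-indole-3-carboxamide | COC(OC)C(NC(=O)c1c[nH]c2ccccc12)S(=O)(=O)c1ccc(C)cc1
F2 | step 1 | N-(2,2-dimethoxyethylidene)-1H-indole-3-carboxamide | COC(OC)C=NC(=O)c1c[nH]c2ccccc12
F3 | step 2 | racemic N-[1-(6-bromo-1H-indol-3-yl)-2,2-dimethoxyethyl]-1H-indole-3-carbothioamide | COC(OC)C(NC(=S)c1c[nH]c2ccccc12)c1c[nH]c2cc(Br)ccc12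
F4 | step 2 | racemic methyl N-[1-(6-bromo-1H-indol-3-yl)-2,2-dimethoxyethyl]-1H-indole-3-carbimidothioate | COC(OC)C(N=C(SC)c1c[nH]c2ccccc12)c1c[nH]c2cc(Br)ccc12
F5 | step 2 | racemic N'-[1-(6-bromo-1H-indol-3-yl)-2,2-dimethoxyethyl]-1H-indole-3-carboximidamide | COC(OC)C(NC(=N)c1c[nH]c2ccccc12)c1c[nH]c2cc(Br)ccc12
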